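**Plan**

- Numbering: tridecane chain, C1 = benzylic CH2, C2 = CH(OAc), C8 = ketone, C9–C13 = pentyl.
- Retrosynthesis: cut C6–C7 first (as a C6=C7 enone made by cross-metathesis), then the aryl–C1 bond (aryl Grignard plus epoxide), then C3–C4 (butenyl Grignard plus epichlorohydrin).
- Enabling feature: C6–C7 is the α,β bond of the C8 ketone and both atoms are plain CH2 groups in an acyclic chain. The only ring, the benzene ring, is remote and uninvolved. The bond can therefore be made as an enone C=C between a terminal alkene and a vinyl ketone, and the extra unsaturation is removed afterwards.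
- Forward: (R)-epichlorohydrin is extended to an (R)-alkenyl epoxide, the aryl group is added, the alcohol is acetylated, and the C7–C13 vinyl ketone is joined by cross-metathesis. One hydrogenation then saturates C6=C7 and frees the phenol.
- Stereochemistry: C2 (R) comes from (R)-epichlorohydrin (chiral pool). Both epoxide openings occur at CH2 termini, so the C2–O bond is never broken.

Key step: step 6

Remark: 3-bromo-5-methoxyphenol, (R)-epichlorohydrin, but-3-enylmagnesium bromide (THF solution) and oct-1-en-3-one are taken as commercial; the target is (R) at C2 (OAc > CH2Ar > CH2 chain > H).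

**Step 1**
Reactants: 1 3-bromo-5-methoxyphenol
Product: 2 1-(benzyloxy)-3-bromo-5-methoxybenzene
Conditions: BnBr, K2CO3, DMF, rt
Reagents that add atoms: benzyl bromide, BrCc1ccccc1
Why: Williamson ether synthesis (SN2 of the phenoxide on benzyl bromide) should be clean because the phenol is the only acidic site; the benzyl ether masks the phenol through the organomagnesium step and is later removed in the same operation that saturates the enone.

**Step 2**
Reactants: 3 (R)-epichlorohydrin; 4 but-3-en-1-ylmagnesium bromide
Product: 5 (R)-1-chlorohept-6-en-2-ol
Conditions: CuI (10 mol%), THF, −40 → −20 °C; then 1 M HCl, 0 °C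
Reagents that add atoms: none
Why: Cu(I)-catalysed Grignard opening of a terminal epoxide (cuprate SN2) should occur at the unsubstituted oxirane CH2 faster than displacement of the primary chloride at low temperature, so the C–O bond at the stereocentre is never broken, the (R) configuration of 3 is carried into 5, and isolation at the chlorohydrin stage keeps any product of direct chloride displacement (which would lead to the enantiomeric epoxide) out of the main line.

**Step 3**
Reactants: 5 (R)-1-chlorohept-6-en-2-ol
Product: 6 (R)-2-(pent-4-en-1-yl)oxirane
Conditions: NaOH (powdered), Et2O, rt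
Reagents that add atoms: none
Why: Intramolecular Williamson etherification (3-exo-tet) in which the alkoxide displaces the neighbouring primary chloride; the stereocentre only carries the nucleophilic oxygen and is not a reacting carbon, so the (R) configuration is retained.

**Step 4**
Reactants: 2 1-(benzyloxy)-3-bromo-5-methoxybenzene; 6 (R)-2-(pent-4-en-1-yl)oxirane
Product: 8 (R)-1-[3-(benzyloxy)-5-methoxyphenyl]hept-6-en-2-ol, via arylmagnesium bromide 7 (not isolated)
Conditions: Mg, I2 (cat.), THF, 65 °C; then CuI (10 mol%), 6, −30 → 0 °C; then 1 M HCl, 0 °C
Reagents that add atoms: none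
Why: Grignard formation (Mg insertion into the aryl C–Br bond) followed by Cu(I)-catalysed SN2 opening of the monosubstituted epoxide at its CH2 terminus should form the aryl–C1 bond regioselectively; the stereocentre is not a reacting centre, so (R)-6 gives (R)-8, and the terminal alkene and benzyl ether are inert to the arylcopper species.

**Step 5**
Reactants: 8 (R)-1-[3-(benzyloxy)-5-methoxyphenyl]hept-6-en-2-ol
Product: 9 (R)-1-[3-(benzyloxy)-5-methoxyphenyl]hept-6-en-2-yl acetate
Conditions: Ac2O, pyridine, DMAP (cat.), CH2Cl2, 0 °C → rt
Reagents that add atoms: acetic anhydride, CC(=O)OC(C)=O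
Why: DMAP-catalysed acylation (nucleophilic catalysis via the N-acetylpyridinium ion) takes place at oxygen with retention at C2, installs the acetate of the target and removes the free hydroxyl before the enone is made.

**Step 6**
Reactants: 9 (R)-1-[3-(benzyloxy)-5-methoxyphenyl]hept-6-en-2-yl acetate; 10 oct-1-en-3-one
Product: 11 (R,E)-1-[3-(benzyloxy)-5-methoxyphenyl]-8-oxotridec-6-en-2-yl acetate
Conditions: Hoveyda–Grubbs II (5 mol%), 10 (3 equiv), CH2Cl2, 40 °C
Reagents that add atoms: none
Why: Olefin cross-metathesis: the Ru alkylidene enters at the unhindered terminal alkene of 9 (type I olefin), the new alkylidene undergoes [2+2] cycloaddition with the electron-poor vinyl group of 10 (type II olefin), and the ruthenacyclobutane collapses by retro-[2+2] to the C6=C7 enone with loss of ethylene, which drives the equilibrium. The closest known reaction type is the cross-metathesis of terminal alkenes with alkyl vinyl ketones and acrylates under second-generation Ru catalysts. No ring is closed and no stereocentre is created; the only new stereo-element, the C6=C7 geometry, should be E under thermodynamic control and is erased in step 7 in any case. The selectivity needed is cross- over homo-coupling, and it rests on the electronic difference of the partners: 10 homodimerises slowly, whereas any homodimer of 9 remains a competent substrate and should be funnelled to 11 by the excess of 10. The C2 stereocentre lies four atoms from the reacting alkene and carries an acetate, so it cannot epimerise and cannot add to the new enone (a free C2 hydroxyl could close a tetrahydropyran by 6-exo-trig oxa-Michael addition). Because C7 becomes the α-carbon of the C8 carbonyl, the ketone arrives in place and unprotected, with none of the regiochemistry, polyalkylation or acetate-cleavage problems of an enolate alkylation of heptan-2-one.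

**Step 7**
Reactants: 11 (R,E)-1-[3-(benzyloxy)-5-methoxyphenyl]-8-oxotridec-6-en-2-yl acetate
Product: 12 (R)-1-(3-hydroxy-5-methoxyphenyl)-8-oxotridecan-2-yl acetate
Conditions: H2 (1 atm), 10% Pd/C, EtOAc, rt
Reagents that add atoms: none
Why: Heterogeneous catalytic hydrogenation with concurrent hydrogenolysis: Pd/C under H2 should saturate the conjugated C6=C7 bond and cleave the benzylic C–O bond of the aryl benzyl ether, while the dialkyl ketone, the non-benzylic secondary acetate, the aryl methyl ether and the C2 stereocentre are inert under these mild conditions.

**Compound list**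

1 | 3-bromo-5-methoxyphenol | COc1cc(O)cc(Br)c1 | starting material
2 | 1-(benzyloxy)-3-bromo-5-methoxybenzene | COc1cc(Br)cc(OCc2ccccc2)c1 | intermediate
3 | (R)-epichlorohydrin, (R)-2-(chloromethyl)oxirane | ClC[C@H]1CO1 | starting material
4 | but-3-en-1-ylmagnesium bromide | C=CCC[Mg]Br | starting material
5 | (R)-1-chlorohept-6-en-2-ol | ClC[C@H](O)CCCC=C | intermediate
6 | (R)-2-(pent-4-en-1-yl)oxirane | C=CCCC[C@@H]1CO1 | intermediate
7 | [3-(benzyloxy)-5-methoxyphenyl]magnesium bromide | COc1cc(OCc2ccccc2)cc([Mg]Br)c1 | intermediate (not isolated)
8 | (R)-1-[3-(benzyloxy)-5-methoxyphenyl]hept-6-en-2-ol | C=CCCC[C@H](Cc1cc(OCc2ccccc2)cc(OC)c1)O | intermediate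
9 | (R)-1-[3-(benzyloxy)-5-methoxyphenyl]hept-6-en-2-yl acetate | C=CCCC[C@H](Cc1cc(OCc2ccccc2)cc(OC)c1)OC(C)=O | intermediate
10 | oct-1-en-3-one | CCCCCC(=O)C=C | starting material
11 | (R,E)-1-[3-(benzyloxy)-5-methoxyphenyl]-8-oxotridec-6-en-2-yl acetate | CCCCCC(=O)/C=C/CCC[C@H](Cc1cc(OCc2ccccc2)cc(OC)c1)OC(C)=O | intermediate
12 | (R)-1-(3-hydroxy-5-methoxyphenyl)-8-oxotridecan-2-yl acetate | CCCCCC(=O)CCCCC[C@H](Cc1cc(O)cc(OC)c1)OC(C)=O | target

**Summary**

Total step count: 7. Longest linear sequence: 6 steps (3 → 5 → 6 → 8 → 9 → 11 → 12).

Steps most likely to fail: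

1. Step 6. The risk is chain-walking isomerisation of the terminal alkene by Ru–H species formed on catalyst decomposition, which after metathesis would give a chain one carbon short, and stalling at the homodimer of the type I olefin. The fallback makes the same C6=C7 bond by olefination instead of metathesis. It sets out from 9: Lemieux–Johnson cleavage (OsO4 cat., NaIO4, 2,6-lutidine, dioxane/H2O) should give the aldehyde (R)-1-[3-(benzyloxy)-5-methoxyphenyl]-6-oxohexan-2-yl acetate F1. A Horner–Wadsworth–Emmons reaction of this aldehyde with commercial dimethyl (2-oxoheptyl)phosphonate (CCCCCC(=O)CP(=O)(OC)OC) under Masamune–Roush conditions (LiCl, i-Pr2NEt, MeCN, rt) should give the E-enone and comes back to the route at 11.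

2. Step 4. The risk is sluggish magnesium insertion into the electron-rich aryl bromide with biaryl homocoupling, and competing opening of the epoxide by bromide from the Schlenk equilibrium. The fallback forms the aryl–carbon bond by Pd catalysis, takes the stereocentre from a kinetic resolution and reverses the roles of the partners. It sets out from 2: Stille allylation (allyltributylstannane, C=CC[Sn](CCCC)(CCCC)CCCC, Pd(PPh3)4, toluene, 110 °C) should give 1-allyl-3-(benzyloxy)-5-methoxybenzene F2. Epoxidation with mCPBA (CH2Cl2, 0 °C) should give rac-2-[3-(benzyloxy)-5-methoxybenzyl]oxirane F3. Jacobsen hydrolytic kinetic resolution with (S,S)-(salen)Co(III)OAc and 0.55 equiv H2O is expected, by analogy with simple alkyl-substituted terminal epoxides, to hydrolyse the (R)-epoxide and leave (S)-2-[3-(benzyloxy)-5-methoxybenzyl]oxirane F4, at the cost of the other enantiomer. CuI-catalysed opening of F4 at its CH2 terminus with 4 (THF, −30 → 0 °C, then 1 M HCl) comes back to the route at 8; the descriptor changes from S to R only because the CIP priorities change.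

3. Step 7. The risk is poisoning of the Pd surface by ruthenium residues carried over from step 6, so that hydrogenolysis of the benzyl ether stalls, and over-reduction of the C8 ketone if the conditions are forced. The fallback separates the two events and avoids heterogeneous hydrogenation. It sets out from 11: conjugate reduction with Stryker's reagent ([(Ph3P)CuH]6 cat., PMHS, toluene, rt, then aqueous fluoride work-up) should give (R)-1-[3-(benzyloxy)-5-methoxyphenyl]-8-oxotridecan-2-yl acetate F5. Lewis-acid debenzylation (BCl3, pentamethylbenzene, CH2Cl2, −78 °C), which should spare the aryl methyl ether, the acetate and the ketone at this temperature, comes back to the route at 12.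

**Further compounds**

F1 | step 6 | (R)-1-[3-(benzyloxy)-5-methoxyphenyl]-6-oxohexan-2-yl acetate | O=CCCC[C@H](Cc1cc(OCc2ccccc2)cc(OC)c1)OC(C)=O
F2 | step 4 | 1-allyl-3-(benzyloxy)-5-methoxybenzene | C=CCc1cc(OCc2ccccc2)cc(OC)c1
F3 | step 4 | rac-2-[3-(benzyloxy)-5-methoxybenzyl]oxirane | COc1cc(OCc2ccccc2)cc(CC2CO2)c1
F4 | step 4 | (S)-2-[3-(benzyloxy)-5-methoxybenzyl]oxirane | COc1cc(OCc2ccccc2)cc(C[C@H]2CO2)c1
F5 | step 7 | (R)-1-[3-(benzyloxy)-5-methoxyphenyl]-8-oxotridecan-2-yl acetate | CCCCCC(=O)CCCCC[C@H](Cc1cc(OCc2ccccc2)cc(OC)c1)OC(C)=O
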